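## Retrosynthetic overview

1. No ring is built: rings A, B and C of all four units and every C2/C3 stereocentre come from commercial (−)-epicatechin (1), masked with benzyl bromide (2) as tetrabenzyl ether 3.
2. C4 of 3 is activated by DDQ oxidation in the presence of 2-ethoxyethanol (4) to the 4β-alkoxy electrophile 5; 3 + 5 form the first C4–C8 bond (dimer 6).
3. Dimer 6 is used twice: as the C8 nucleophile and, after the same C4 oxidation, as the dimeric electrophile 7.
4. Key disconnection: the central interflavan C4–C8 bond, made by a [2+2] Lewis-acid Friedel–Crafts union of 6 and 7 to the benzylated tetramer 8; each new C4 centre is set 4β by attack on the face opposite the C3 hydroxyl and the C2 aryl group.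
5. Global hydrogenolysis of the sixteen benzyl ethers releases the target tetramer 9.

Assumption: (−)-epicatechin (2R,3R, high ee) is purchased; dimer 6 is made once on scale and divided between steps 4 and 5.

## Route

Step 1
Reactants: 1 (−)-epicatechin; 2 benzyl bromide
Product: 3 5,7,3',4'-tetra-O-benzyl-(−)-epicatechin [(2R,3R)-5,7-bis(benzyloxy)-2-[3,4-bis(benzyloxy)phenyl]chroman-3-ol]
Conditions: BnBr (4.4 equiv), K2CO3 (4.5 equiv), degassed DMF, N2, 0 °C → rt, 24 h
Reagents that add atoms: benzyl bromide (2), BrCc1ccccc1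
Why: Fourfold Williamson ether synthesis in which K2CO3 ionises only the four phenols (not the C3 alcohol) and the O-benzylation touches neither stereocentre, while the cold, oxygen-free, weakly basic medium avoids C2 epimerisation.

Step 2
Reactants: 3 5,7,3',4'-tetra-O-benzyl-(−)-epicatechin; 4 2-ethoxyethanol
Product: 5 4β-(2-ethoxyethoxy)-5,7,3',4'-tetra-O-benzyl-(−)-epicatechin [(2R,3R,4S)-5,7-bis(benzyloxy)-2-[3,4-bis(benzyloxy)phenyl]-4-(2-ethoxyethoxy)chroman-3-ol; 2,3-cis, 3,4-trans]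
Conditions: DDQ (2.0 equiv), EtOCH2CH2OH (5 equiv), CH2Cl2, rt, 2 h
Reagents that add atoms: 2-ethoxyethanol (4), CCOCCO
Why: DDQ benzylic oxidation (hydride abstraction at C4, which is activated by the three oxygens of ring A far more than C2–H is by ring B) with capture of the cation by the alcohol on the β face, opposite the C3 hydroxyl and the C2 aryl group, which sets C4 as 4β (S).

Step 3
Reactants: 3 5,7,3',4'-tetra-O-benzyl-(−)-epicatechin (3.0 equiv, excess recovered); 5 4β-(2-ethoxyethoxy)-5,7,3',4'-tetra-O-benzyl-(−)-epicatechin (1.0 equiv)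
Product: 6 octa-O-benzyl epicatechin-(4β→8)-epicatechin dimer [5,7,3',4'-tetra-O-benzylepicatechin-(4β→8)-5,7,3',4'-tetra-O-benzylepicatechin; upper unit 2R,3R,4R, lower unit 2R,3R; both 3-OH free]
Conditions: Yb(OTf)3 (1.0 equiv), CH2Cl2, rt, 3 h
Reagents that add atoms: none
Why: Lewis-acid-promoted Friedel–Crafts alkylation through the C4 cation, in which Yb(OTf)3 ionises the C4 ether of 5 and ring A of 3 attacks through its less hindered C8 on the β face, opposite the C3 hydroxyl and the C2 aryl group, setting the new C4 centre as 4β (R, 3,4-trans) under substrate control.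

Step 4
Reactants: 6 octa-O-benzyl epicatechin-(4β→8)-epicatechin dimer; 4 2-ethoxyethanol
Product: 7 octa-O-benzyl epicatechin-(4β→8)-epicatechin dimer with a 4β-(2-ethoxyethoxy) group on C4 of the lower unit [upper unit 2R,3R,4R; lower unit 2R,3R,4S]
Conditions: DDQ (2.5 equiv), EtOCH2CH2OH (10 equiv), CH2Cl2, rt, 3 h
Reagents that add atoms: 2-ethoxyethanol (4), CCOCCO
Why: The same DDQ benzylic oxidation/etherification as step 2, selective because the lower unit holds the only C4 methylene whereas the interflavan C4–H is a crowded diarylmethine that cannot align with either arene for hydride loss, and the alcohol again adds on the β face (4β, S).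

Step 5
Reactants: 6 octa-O-benzyl epicatechin-(4β→8)-epicatechin dimer (2.0 equiv, excess recovered); 7 lower-unit 4β-(2-ethoxyethoxy) octa-O-benzyl dimer (1.0 equiv)
Product: 8 hexadeca-O-benzyl ether of the target tetramer [[5,7,3',4'-tetra-O-benzylepicatechin-(4β→8)]3-5,7,3',4'-tetra-O-benzylepicatechin; two upper units 2R,3R,4R, third unit 2R,3R,4S, terminal unit 2R,3R; four 3-OH free]
Conditions: Yb(OTf)3 (1.0 equiv), CH2Cl2, rt, 6 h; silica gel, then preparative GPC
Reagents that add atoms: none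
Why: Friedel–Crafts alkylation as in step 3, in which the ionised lower-unit C4 of 7 is attacked by C8 of the upper unit of 6 (the only free arene position next to the ring oxygen and not wedged between two benzyloxy groups) on the β face, setting the last C4 centre as 4β (R).

Step 6
Reactants: 8 hexadeca-O-benzyl ether of the target tetramer
Product: 9 target tetramer [epicatechin-(4β→8)-epicatechin-(4β→8)-epicatechin-(4β→8)-epicatechin]
Conditions: H2 (1 atm), Pd(OH)2/C (20 wt %), THF/MeOH/H2O (20:1:1), rt, 2 h; filter, lyophilise, Sephadex gel-filtration column then reversed-phase HPLC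
Reagents that add atoms: none
Why: Catalytic hydrogenolysis of all sixteen benzyl ethers under neutral conditions, which leaves the C–C interflavan bonds and all eleven stereocentres untouched.

## Compound list

1 | (−)-epicatechin, (2R,3R)-2-(3,4-dihydroxyphenyl)chromane-3,5,7-triol | Oc1cc(O)c2c(c1)O[C@H](c1ccc(O)c(O)c1)[C@H](O)C2 | starting material

2 | benzyl bromide | BrCc1ccccc1 | starting material

3 | 5,7,3',4'-tetra-O-benzyl-(−)-epicatechin, (2R,3R)-5,7-bis(benzyloxy)-2-[3,4-bis(benzyloxy)phenyl]chroman-3-ol | c3ccccc3COc1cc(OCc3ccccc3)c2c(c1)O[C@H](c1ccc(OCc3ccccc3)c(OCc3ccccc3)c1)[C@H](O)C2 | intermediate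

4 | 2-ethoxyethanol | CCOCCO | starting material

5 | 4β-(2-ethoxyethoxy)-5,7,3',4'-tetra-O-benzyl-(−)-epicatechin, (2R,3R,4S) | c3ccccc3COc1cc(OCc3ccccc3)c2c(c1)O[C@H](c1ccc(OCc3ccccc3)c(OCc3ccccc3)c1)[C@H](O)[C@H]2OCCOCC | intermediate

6 | octa-O-benzyl epicatechin-(4β→8)-epicatechin dimer, tetra-O-benzylepicatechin-(4β→8)-tetra-O-benzylepicatechin (upper 2R,3R,4R; lower 2R,3R) | c3ccccc3COc1cc(OCc3ccccc3)c2c(c1)O[C@H](c1ccc(OCc3ccccc3)c(OCc3ccccc3)c1)[C@H](O)[C@H]2c1c(OCc3ccccc3)cc(OCc3ccccc3)c2c1O[C@H](c1ccc(OCc3ccccc3)c(OCc3ccccc3)c1)[C@H](O)C2 | intermediate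

7 | octa-O-benzyl epicatechin-(4β→8)-epicatechin dimer bearing 4β-(2-ethoxyethoxy) on the lower unit (upper 2R,3R,4R; lower 2R,3R,4S) | c3ccccc3COc1cc(OCc3ccccc3)c2c(c1)O[C@H](c1ccc(OCc3ccccc3)c(OCc3ccccc3)c1)[C@H](O)[C@H]2c1c(OCc3ccccc3)cc(OCc3ccccc3)c2c1O[C@H](c1ccc(OCc3ccccc3)c(OCc3ccccc3)c1)[C@H](O)[C@H]2OCCOCC | intermediate

8 | hexadeca-O-benzyl ether of the target tetramer (two upper units 2R,3R,4R, third unit 2R,3R,4S; terminal unit 2R,3R) | c3ccccc3COc1cc(OCc3ccccc3)c2c(c1)O[C@H](c1ccc(OCc3ccccc3)c(OCc3ccccc3)c1)[C@H](O)[C@H]2c1c(OCc3ccccc3)cc(OCc3ccccc3)c2c1O[C@H](c1ccc(OCc3ccccc3)c(OCc3ccccc3)c1)[C@H](O)[C@H]2c1c(OCc3ccccc3)cc(OCc3ccccc3)c2c1O[C@H](c1ccc(OCc3ccccc3)c(OCc3ccccc3)c1)[C@H](O)[C@H]2c1c(OCc3ccccc3)cc(OCc3ccccc3)c2c1O[C@H](c1ccc(OCc3ccccc3)c(OCc3ccccc3)c1)[C@H](O)C2 | intermediate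

9 | target tetramer, epicatechin-(4β→8)-epicatechin-(4β→8)-epicatechin-(4β→8)-epicatechin | Oc1cc(O)c2c(c1)O[C@H](c1ccc(O)c(O)c1)[C@H](O)[C@H]2c1c(O)cc(O)c2c1O[C@H](c1ccc(O)c(O)c1)[C@H](O)[C@H]2c1c(O)cc(O)c2c1O[C@H](c1ccc(O)c(O)c1)[C@H](O)[C@H]2c1c(O)cc(O)c2c1O[C@H](c1ccc(O)c(O)c1)[C@H](O)C2 | target

## Summary and risk

Total step count: 6.
Longest linear sequence: 6 steps (1 → 3 → 5 → 6 → 7 → 8 → 9); compound 6 is the precursor of both partners in step 5.

Three steps most likely to fail: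

**Step 4 (DDQ oxidation of dimer 6).** The risk is competing oxidation at the interflavan methine or at benzyl ethers, giving a low yield of 7. The fallback gives up the dimeric electrophile and grows the chain one unit at a time. It sets out from 6: 6 (2 equiv) and the monomeric electrophile 5 (1 equiv) with Yb(OTf)3 in CH2Cl2 at rt give the benzylated trimer, dodeca-O-benzyl epicatechin-(4β→8)-epicatechin-(4β→8)-epicatechin F1 (C8 of the top unit of 6 attacks, 4β as before). F1 (1.5 equiv) and a further equivalent of 5 under the same conditions give the benzylated tetramer, so the fallback comes back to the route at 8, which then enters step 6.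

**Step 5 ([2+2] coupling).** The risk is that 7 still has a free upper-unit C8, so it can self-condense, and product 8 can be extended further by 7. The fallback caps that position with bromine from the monomer stage, where the regiochemistry of bromination is reliable. It sets out from 3: NBS (1.0 equiv) in CH2Cl2 at −78 → −20 °C brominates C8, the most reactive ring A position, to give 8-bromo-5,7,3',4'-tetra-O-benzyl-(−)-epicatechin F2. DDQ and 2-ethoxyethanol (4) as in step 2 give the capped monomeric electrophile 8-bromo-4β-(2-ethoxyethoxy)-5,7,3',4'-tetra-O-benzylepicatechin F3. F3 with 3 (1.5 equiv) and Yb(OTf)3 in CH2Cl2 gives the capped dimer 8-bromo-octa-O-benzyl epicatechin-(4β→8)-epicatechin F4 (bromine on C8 of the upper unit). DDQ and 4 as in step 4 give the capped dimeric electrophile, the lower-unit 4β-(2-ethoxyethoxy) ether of the 8-bromo-octa-O-benzyl dimer F5. F5 with 6 (1.2 equiv) and Yb(OTf)3 in CH2Cl2 gives the 8-bromo-hexadeca-O-benzyl tetramer F6, which can neither form from a self-condensing electrophile nor be extended at its top unit. H2, Pd(OH)2/C, Et3N (2 equiv), THF/MeOH/H2O removes the bromine and all sixteen benzyl groups at once, so the fallback comes back at 9.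

**Step 6 (sixteenfold hydrogenolysis).** The risk is loss or oxidation of the very polar free polyphenol during isolation, and inseparable partially debenzylated material. The fallback isolates through a chromatographable peracetate and makes deacylation the last reaction. It sets out from 8: hydrogenolysis as in step 6, then the crude 9 is acetylated at once in the same flask (Ac2O, pyridine, DMAP, rt) to the icosa-O-acetyl derivative of the target tetramer F7, purified on silica gel. Hydrazinolysis (N2H4·H2O, degassed THF/MeOH, under argon, 0 °C → rt; reducing and only weakly basic, which limits quinone formation and C2 epimerisation) then comes back at 9.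

## Further compounds

F1 | step 4 | dodeca-O-benzyl epicatechin-(4β→8)-epicatechin-(4β→8)-epicatechin trimer, [tetra-O-benzylepicatechin-(4β→8)]2-tetra-O-benzylepicatechin | c3ccccc3COc1cc(OCc3ccccc3)c2c(c1)O[C@H](c1ccc(OCc3ccccc3)c(OCc3ccccc3)c1)[C@H](O)[C@H]2c1c(OCc3ccccc3)cc(OCc3ccccc3)c2c1O[C@H](c1ccc(OCc3ccccc3)c(OCc3ccccc3)c1)[C@H](O)[C@H]2c1c(OCc3ccccc3)cc(OCc3ccccc3)c2c1O[C@H](c1ccc(OCc3ccccc3)c(OCc3ccccc3)c1)[C@H](O)C2

F2 | step 5 | 8-bromo-5,7,3',4'-tetra-O-benzyl-(−)-epicatechin, (2R,3R) | c3ccccc3COc1cc(OCc3ccccc3)c2c(c1Br)O[C@H](c1ccc(OCc3ccccc3)c(OCc3ccccc3)c1)[C@H](O)C2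

F3 | step 5 | 8-bromo-4β-(2-ethoxyethoxy)-5,7,3',4'-tetra-O-benzylepicatechin, (2R,3R,4S) | c3ccccc3COc1cc(OCc3ccccc3)c2c(c1Br)O[C@H](c1ccc(OCc3ccccc3)c(OCc3ccccc3)c1)[C@H](O)[C@H]2OCCOCC

F4 | step 5 | 8-bromo-octa-O-benzyl epicatechin-(4β→8)-epicatechin dimer (bromine on C8 of the upper unit) | c3ccccc3COc1cc(OCc3ccccc3)c2c(c1Br)O[C@H](c1ccc(OCc3ccccc3)c(OCc3ccccc3)c1)[C@H](O)[C@H]2c1c(OCc3ccccc3)cc(OCc3ccccc3)c2c1O[C@H](c1ccc(OCc3ccccc3)c(OCc3ccccc3)c1)[C@H](O)C2

F5 | step 5 | lower-unit 4β-(2-ethoxyethoxy) ether of the 8-bromo-octa-O-benzyl epicatechin-(4β→8)-epicatechin dimer | c3ccccc3COc1cc(OCc3ccccc3)c2c(c1Br)O[C@H](c1ccc(OCc3ccccc3)c(OCc3ccccc3)c1)[C@H](O)[C@H]2c1c(OCc3ccccc3)cc(OCc3ccccc3)c2c1O[C@H](c1ccc(OCc3ccccc3)c(OCc3ccccc3)c1)[C@H](O)[C@H]2OCCOCC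

F6 | step 5 | 8-bromo-hexadeca-O-benzyl ether of the target tetramer (bromine on C8 of the top unit) | c3ccccc3COc1cc(OCc3ccccc3)c2c(c1Br)O[C@H](c1ccc(OCc3ccccc3)c(OCc3ccccc3)c1)[C@H](O)[C@H]2c1c(OCc3ccccc3)cc(OCc3ccccc3)c2c1O[C@H](c1ccc(OCc3ccccc3)c(OCc3ccccc3)c1)[C@H](O)[C@H]2c1c(OCc3ccccc3)cc(OCc3ccccc3)c2c1O[C@H](c1ccc(OCc3ccccc3)c(OCc3ccccc3)c1)[C@H](O)[C@H]2c1c(OCc3ccccc3)cc(OCc3ccccc3)c2c1O[C@H](c1ccc(OCc3ccccc3)c(OCc3ccccc3)c1)[C@H](O)C2

F7 | step 6 | icosa-O-acetyl derivative of the target tetramer (all twenty hydroxyls acetylated, stereocentres as in 9) | CC(=O)Oc1cc(OC(C)=O)c2c(c1)O[C@H](c1ccc(OC(C)=O)c(OC(C)=O)c1)[C@H](OC(C)=O)[C@H]2c1c(OC(C)=O)cc(OC(C)=O)c2c1O[C@H](c1ccc(OC(C)=O)c(OC(C)=O)c1)[C@H](OC(C)=O)[C@H]2c1c(OC(C)=O)cc(OC(C)=O)c2c1O[C@H](c1ccc(OC(C)=O)c(OC(C)=O)c1)[C@H](OC(C)=O)[C@H]2c1c(OC(C)=O)cc(OC(C)=O)c2c1O[C@H](c1ccc(OC(C)=O)c(OC(C)=O)c1)[C@H](OC(C)=O)C2
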